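**Strategy.** Phyltetralin is read as a masked C2-symmetric dimer of two 3,4-dimethoxycinnamyl units: C1/C2 and C4/C3 of the saturated ring are their ArCH–CH pairs, joined at C2–C3. The route builds the all-trans 1,2-diveratryl-3,4-bis(methoxymethyl)cyclobutane (a truxinate-type head-to-head photodimer, made single-handed with a threitol tether) and, in the last step, lets acid cleave its strained bis-benzylic bond. The veratryl-stabilised cation released is captured by the ortho carbon of the other arene, so the four-membered ring C1–C2–C3–C4 grows by C4a and C8a into the tetralin ring, forming C1–C8a and fixing C1 under control of C2.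

Key step: step 5

Assumption: the route is written for the enantiomer of the threitol tether that favours the (1S,2S) pairing of the ester-bearing cyclobutane carbons in step 2; the two pairings are separable diastereomers, and both hands of the diol are equally available.

Step 1
Reactants: 1 (E)-3,4-dimethoxycinnamic acid (2.2 equiv); 2 trans-2,2-dimethyl-1,3-dioxolane-4,5-dimethanol, used as whichever enantiomer delivers the (1S,2S) pairing in step 2
Product: 3 bis[(E)-3,4-dimethoxycinnamate] of diol 2
Conditions: DIC, DMAP (cat.), CH2Cl2, 0 °C to rt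
Reagents that add atoms: none
Why: Steglich esterification of both primary hydroxyls of the C2-symmetric diol should proceed under neutral conditions that leave the acetonide and the E-alkenes untouched, and no stereocentre is formed.

Step 2
Reactants: 3 threitol bis-cinnamate
Product: 4 tethered all-trans δ-truxinate (ten-membered bis-lactone)
Conditions: fac-Ir(dFppy)3 (1 mol%), degassed MeCN (5 mM), 450 nm LEDs, rt; chromatography
Reagents that add atoms: none
Why: Triplet-sensitised intramolecular [2+2] photocycloaddition of the tethered bis-cinnamate (template-directed cinnamate photodimerisation) should run stepwise through a relaxed bis-benzylic 1,4-diradical, so that the tether enforces head-to-head union and a trans-diester, the aryl groups settle trans to their neighbours, and the trans-acetonide turns the (S,S) and (R,R) pairings of the ester-bearing carbons into separable diastereomers.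

Step 3
Reactants: 4 tethered δ-truxinate
Product: 5 [(1S,2S,3R,4R)-3,4-bis(3,4-dimethoxyphenyl)cyclobutane-1,2-diyl]dimethanol
Conditions: LiAlH4, THF, 0 °C to rt; Fieser work-up
Reagents that add atoms: none
Why: Hydride reduction of both lactone carbonyls should release the cyclobutane diol and the tether diol 2 without touching the four ring stereocentres, the all-trans ester carbons being the stable epimers in any case.

Step 4
Reactants: 5 cyclobutane diol
Product: 6 (1R,2R,3S,4S)-1,2-bis(3,4-dimethoxyphenyl)-3,4-bis(methoxymethyl)cyclobutane
Conditions: NaH, MeI, THF/DMF, 0 °C to rt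
Reagents that add atoms: iodomethane (MeI), CI
Why: Williamson etherification of two unhindered primary alkoxides is reliable and caps both oxygens so that neither can trap the benzylic cation of the next step.

Step 5
Reactants: 6 bis(methoxymethyl)cyclobutane
Product: 8 (1R,2S,3S)-phyltetralin, via ring-opened benzylic cation 7 (not isolated)
Conditions: TfOH (0.2 equiv), degassed HFIP (0.02 M), Ar, 0 °C to rt
Reagents that add atoms: none
Why: Proposed new method: TfOH protonates one veratryl ring ortho to the cyclobutane (para to its 3-OMe); the arenium ion carries positive charge on the ipso carbon, which is β to the bis-benzylic C1–C2 bond of cyclobutane 6, so a strain-driven Grob-type heterolysis (about 26 kcal/mol of ring strain) opens the ring, the transient isotoluene is reprotonated at the former ring carbon, and the veratryl-stabilised cation 7 attacks the ortho carbon of that same arene, a net acid-catalysed 1,3-shift that inserts C4a and C8a into the four-membered ring. The closest known reaction types are the TfOH/HFIP ring-opening hydroarylation of arylcyclopropanes and donor–acceptor cyclobutanes, the cyclobutylcarbinyl-cation ring opening of pinenes, and the acid-mediated closure of 7-oxygenated dibenzylbutane lignans to aryltetralins, which runs through the same kind of cation as 7. The six-membered ring closes in the 6-endo-trig (Ar2-6) Friedel–Crafts mode. Tetralin C2 and C3 are the untouched C4 and C3 of 6 (its aryl-bearing centres are erased, so any aryl epimer of 6 converges), and the new C1 is set by the neighbouring C2 through a chair-like transition state with the aryl and both methoxymethyl groups pseudo-equatorial, which should give the 1,2-trans (1R) isomer. The step needs attack para to the 3-OMe (the future C8a) and not at the hindered carbon between side chain and OMe, and it needs reprotonation and ring closure to outrun a second fragmentation (cationic cycloreversion) or E1 loss of the C2 proton; the C2 symmetry of 6 (either ring gives the same cation), the electronic bias of the veratryl ring and the non-nucleophilic ionising medium are expected to secure both.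

**Compound list**

1 | (E)-3-(3,4-dimethoxyphenyl)acrylic acid (3,4-dimethoxycinnamic acid) | COc1ccc(/C=C/C(=O)O)cc1OC | starting material
2 | trans-2,2-dimethyl-1,3-dioxolane-4,5-dimethanol (2,3-O-isopropylidenethreitol; one enantiomer, its configuration not encoded in the SMILES of 2–4) | CC1(C)OC(CO)C(CO)O1 | starting material
3 | (trans-2,2-dimethyl-1,3-dioxolane-4,5-diyl)bis(methylene) bis[(E)-3-(3,4-dimethoxyphenyl)acrylate] | CC1(C)OC(COC(=O)/C=C/c2ccc(OC)c(OC)c2)C(COC(=O)/C=C/c2ccc(OC)c(OC)c2)O1 | intermediate
4 | ten-membered bis-lactone of (1S,2S,3R,4R)-3,4-bis(3,4-dimethoxyphenyl)cyclobutane-1,2-dicarboxylic acid (all-trans, δ-truxinate type) with both CH2OH groups of 2, acetonide retained | O=C1OCC2OC(C)(C)OC2COC(=O)[C@H]3[C@H](c4ccc(OC)c(OC)c4)[C@@H](c4ccc(OC)c(OC)c4)[C@@H]31 | intermediate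
5 | [(1S,2S,3R,4R)-3,4-bis(3,4-dimethoxyphenyl)cyclobutane-1,2-diyl]dimethanol | OC[C@@H]1[C@@H](CO)[C@H](c2ccc(OC)c(OC)c2)[C@H]1c3ccc(OC)c(OC)c3 | intermediate
6 | (1R,2R,3S,4S)-1,2-bis(3,4-dimethoxyphenyl)-3,4-bis(methoxymethyl)cyclobutane | COC[C@@H]1[C@@H](COC)[C@H](c2ccc(OC)c(OC)c2)[C@H]1c3ccc(OC)c(OC)c3 | intermediate
7 | (2S,3S)-1,4-bis(3,4-dimethoxyphenyl)-2,3-bis(methoxymethyl)butan-1-ylium triflate (ring-opened benzylic cation, not isolated) | COC[C@@H]([CH+]c1ccc(OC)c(OC)c1)[C@@H](COC)Cc1ccc(OC)c(OC)c1.[O-]S(=O)(=O)C(F)(F)F | intermediate
8 | phyltetralin, (1R,2S,3S)-1-(3,4-dimethoxyphenyl)-6,7-dimethoxy-2,3-bis(methoxymethyl)-1,2,3,4-tetrahydronaphthalene | COC[C@H]1Cc2cc(OC)c(OC)cc2[C@@H](c2ccc(OC)c(OC)c2)[C@@H]1COC | target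

**Step count and risks**

Total step count: 5. Longest linear sequence: 5 steps (1 → 3 → 4 → 5 → 6 → 8).

Steps most likely to fail:

1. Step 5 (Proposed new method). Protonation may not trigger heterolysis of the strained bond at a useful rate, or the cation may leak into elimination, oligomerisation or a second C–C fragmentation that would erode the C2/C3 configuration. The fallback uses known chemistry only, sets out from 6 and comes back at 8. Hydrogenolysis of the strained bis-benzylic bond (H2, Pd/C, AcOH, 60 °C) would give the dibenzylbutane (2S,3S)-2,3-bis(3,4-dimethoxybenzyl)-1,4-dimethoxybutane F1. Radical benzylic oxidation of one CH2 (t-BuOOH, cat. Rh2(cap)4, partial conversion with recycling) would give the aryl ketone (2S,3S)-1,4-bis(3,4-dimethoxyphenyl)-2,3-bis(methoxymethyl)butan-1-one F2. NaBH4/CeCl3 at –40 °C would give the benzylic alcohol (2S,3S)-1,4-bis(3,4-dimethoxyphenyl)-2,3-bis(methoxymethyl)butan-1-ol F3 (either C1 epimer). TFA in CH2Cl2 at 0 °C would ionise F3 and close the ring to 8 by the established lignan Friedel–Crafts cyclisation, leaving C2/C3 untouched.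

2. Step 2. The tether may discriminate the two faces poorly, or intermolecular oligomerisation may outrun the ten-membered closure. The fallback sets out from 1 and comes back at 5, replacing auxiliary control by resolution. Fischer esterification (MeOH, H2SO4) would give methyl (E)-3-(3,4-dimethoxyphenyl)acrylate F4. Intermolecular Ir-sensitised head-to-head photodimerisation (concentrated DMF, blue LEDs) would give racemic dimethyl all-trans-3,4-bis(3,4-dimethoxyphenyl)cyclobutane-1,2-dicarboxylate F5. Saponification (LiOH, THF/H2O) and classical resolution of the diacid through its diastereomeric salt with 1-phenylethylamine (its enantiomer chosen to crystallise with F6), the configuration being assigned on the crystalline salt, would give (1S,2S,3R,4R)-3,4-bis(3,4-dimethoxyphenyl)cyclobutane-1,2-dicarboxylic acid F6. LiAlH4 in THF would then give 5.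

3. Step 4. Double alkylation may stop at the mono-ether, leaving a hydroxyl that would capture the cation of step 5 as a tetrahydrofuran. The fallback sets out from 5 and comes back at 6 with reversed polarity. MsCl and Et3N in CH2Cl2 at 0 °C would give the bis-mesylate [(1S,2S,3R,4R)-3,4-bis(3,4-dimethoxyphenyl)cyclobutane-1,2-diyl]bis(methylene) dimethanesulfonate F7. Displacement with NaOMe in MeOH/DMF at 60 °C would give 6.

Further compounds
F1 | step 5 | (2S,3S)-2,3-bis(3,4-dimethoxybenzyl)-1,4-dimethoxybutane | COC[C@@H](Cc1ccc(OC)c(OC)c1)[C@@H](COC)Cc1ccc(OC)c(OC)c1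
F2 | step 5 | (2S,3S)-1,4-bis(3,4-dimethoxyphenyl)-2,3-bis(methoxymethyl)butan-1-one | COC[C@@H](C(=O)c1ccc(OC)c(OC)c1)[C@@H](COC)Cc1ccc(OC)c(OC)c1
F3 | step 5 | (2S,3S)-1,4-bis(3,4-dimethoxyphenyl)-2,3-bis(methoxymethyl)butan-1-ol (C1 epimers) | COC[C@@H](C(O)c1ccc(OC)c(OC)c1)[C@@H](COC)Cc1ccc(OC)c(OC)c1
F4 | step 2 | methyl (E)-3-(3,4-dimethoxyphenyl)acrylate | COC(=O)/C=C/c1ccc(OC)c(OC)c1
F5 | step 2 | racemic dimethyl all-trans-3,4-bis(3,4-dimethoxyphenyl)cyclobutane-1,2-dicarboxylate (the 1S,2S,3R,4R enantiomer drawn) | COC(=O)[C@@H]1[C@@H](C(=O)OC)[C@H](c2ccc(OC)c(OC)c2)[C@H]1c3ccc(OC)c(OC)c3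
F6 | step 2 | (1S,2S,3R,4R)-3,4-bis(3,4-dimethoxyphenyl)cyclobutane-1,2-dicarboxylic acid | OC(=O)[C@@H]1[C@@H](C(=O)O)[C@H](c2ccc(OC)c(OC)c2)[C@H]1c3ccc(OC)c(OC)c3
F7 | step 4 | [(1S,2S,3R,4R)-3,4-bis(3,4-dimethoxyphenyl)cyclobutane-1,2-diyl]bis(methylene) dimethanesulfonate | CS(=O)(=O)OC[C@@H]1[C@@H](COS(C)(=O)=O)[C@H](c2ccc(OC)c(OC)c2)[C@H]1c3ccc(OC)c(OC)c3
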